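Ring B carries oxygen at C6 and C9, para to each other across the C5–C10 bond, with methyl groups on C8 and C10: it is a masked 2,6-dimethyl-1,4-benzoquinone. Ring A (C10, C1, C2, C3, C4, C5) is therefore cut at C10–C1 and C4–C5. One catalytic enantioselective Diels–Alder reaction between this quinone and 4-methylpenta-1,3-diene closes ring A, delivers C1–C4 with the gem-dimethyl group and sets the quaternary C10. Both precursors are commercial. Ring B and, later, the lactone arrive as preformed rings from commercial building blocks, so ring A is the only skeletal ring the route has to close. Epimerisation, redox adjustment and side-chain attachment through a C9 spiro-epoxide finish the synthesis.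

Key step: step 1

Remark on numbering: atoms are cited by labdane numbering (decalin C1–C10, ethylene link C11–C12, lactone C13–C16); systematic names use naphthalene locants.

Remark (assumption): the absolute sense of step 1 is assigned from the accepted pre-transition-state model of cationic oxazaborolidine catalysis (quinone bound through the C6 carbonyl, vinylic C5–H held near the ring oxygen, one face covered by a C-aryl group), which points to the (R)-prolinol-derived catalyst for the (8aS)-adduct; should the adduct prove antipodal, the (S)-catalyst is used in the same way.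

Step 1
Reactants: 1 2,6-dimethyl-1,4-benzoquinone; 2 4-methylpenta-1,3-diene
Product: 3 (4aR,8aS)-2,5,5,8a-tetramethyl-4a,5,8,8a-tetrahydronaphthalene-1,4-dione (cis-fused)
Conditions: 2 (4 equiv, slow addition), (R)-1-(2-methylphenyl)-3,3-diphenyltetrahydro-1H,3H-pyrrolo[1,2-c][1,3,2]oxazaborole (20 mol %), Tf2NH (18 mol %), CH2Cl2, −78 to −40 °C
Reagents that add atoms: none
Why: The protonated oxazaborolidine binds the C6 carbonyl (the only one flanked by vinylic C–H) and makes C10 the most electrophilic ring carbon, so the diene adds in a concerted but asynchronous [4+2] cycloaddition in which its CH2 terminus (C1, largest HOMO coefficient) bonds to C10 ahead of the CMe2 terminus (C4) bonding to C5. The closest known reaction type is the oxazaborolidinium-catalysed enantioselective Diels–Alder reaction of alkylated 1,4-benzoquinones with acyclic dienes. Ring A is closed in an intermolecular [4+2] mode, suprafacial on both partners, which gives the cis-fused six-membered ring. The quaternary C10 is set by the catalyst, whose C-aryl group covers one face of the bound C5=C10 bond, and C5 is set relative to C10 by the suprafacial addition (cis, inverted to trans in step 2). The step needs regiocontrol, secured because orbital coefficients and sterics both keep the CMe2 terminus away from the methyl-bearing C10, and site control, which is no issue since the two quinone double bonds are equivalent by symmetry. The angular methyl blocks aromatisation of the adduct.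

Step 2
Reactants: 3 (4aR,8aS)-2,5,5,8a-tetramethyl-4a,5,8,8a-tetrahydronaphthalene-1,4-dione
Product: 5 (2R,4aS,8aS)-2,5,5,8a-tetramethyloctahydronaphthalene-1,4-dione (trans-fused), via cis-fused saturated dione 4 (not isolated)
Conditions: H2 (1 atm), 10% Pd/C, EtOAc, rt; filter; NaOMe (0.2 equiv), MeOH, rt
Reagents that add atoms: none
Why: Catalytic hydrogenation saturates the electron-poor C7=C8 bond and the ring A C2=C3 bond, and methoxide then equilibrates the two enolisable centres (C5 next to the C6 ketone, C8 next to the C9 ketone) to the thermodynamically preferred trans-decalin with the 8-methyl equatorial, away from the axial C10 methyl (base-mediated epimerisation).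

Step 3
Reactants: 5 (2R,4aS,8aS)-2,5,5,8a-tetramethyloctahydronaphthalene-1,4-dione
Product: 6 (1S,2R,4S,4aS,8aS)-2,5,5,8a-tetramethyldecahydronaphthalene-1,4-diol
Conditions: Li, NH3(l)/THF, EtOH, −78 to −33 °C; NH4Cl
Reagents that add atoms: none
Why: Dissolving-metal ketone reduction proceeds through carbanions that are protonated to the thermodynamic equatorial alcohols, so C6 should receive the 6α-hydroxyl that hydride reagents, forced to the α face by the two syn-axial methyls (on C10 and C4), cannot give; the C9 carbinol configuration is irrelevant because step 5 removes it.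

Step 4
Reactants: 6 (1S,2R,4S,4aS,8aS)-2,5,5,8a-tetramethyldecahydronaphthalene-1,4-diol
Product: 7 (1S,3R,4S,4aS,8aS)-4-hydroxy-3,4a,8,8-tetramethyldecahydronaphthalen-1-yl acetate
Conditions: Ac2O (1.1 equiv), pyridine, DMAP (cat.), CH2Cl2, 0 °C
Reagents that add atoms: acetic anhydride CC(=O)OC(C)=O
Why: Selective acetylation should esterify the equatorial C6 hydroxyl, while the C9 hydroxyl, wedged between the quaternary C10 and the methyl-bearing C8, is too hindered to react.

Step 5
Reactants: 7 (1S,3R,4S,4aS,8aS)-4-hydroxy-3,4a,8,8-tetramethyldecahydronaphthalen-1-yl acetate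
Product: 8 (1S,3R,4aS,8aS)-3,4a,8,8-tetramethyl-4-oxodecahydronaphthalen-1-yl acetate
Conditions: Dess–Martin periodinane, NaHCO3, CH2Cl2, rt
Reagents that add atoms: none
Why: Dess–Martin oxidation converts the remaining hindered secondary alcohol to the C9 ketone under neutral conditions that leave the acetate and the C8 centre (already in its thermodynamic configuration) untouched.

Step 6
Reactants: 8 (1S,3R,4aS,8aS)-3,4a,8,8-tetramethyl-4-oxodecahydronaphthalen-1-yl acetate
Product: 9 (1S,3R,4aS,8aS)-3,4a,8,8-tetramethyl-4-methylidenedecahydronaphthalen-1-yl acetate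
Conditions: Zn, CH2Br2, TiCl4, THF/CH2Cl2, 0 °C to rt
Reagents that add atoms: dibromomethane BrCBr
Why: Takai–Lombardo methylenation uses a non-basic zinc/titanium methylene reagent that reacts with hindered, enolisable ketones and ignores esters, so C11 should be installed without cleaving the acetate or disturbing C8.

Step 7
Reactants: 9 (1S,3R,4aS,8aS)-3,4a,8,8-tetramethyl-4-methylidenedecahydronaphthalen-1-yl acetate
Product: 10 (1R,2R,4S,4aS,8aS)-2,5,5,8a-tetramethyloctahydro-1H-spiro[naphthalene-1,2'-oxiran]-4-yl acetate (oxirane oxygen α, opposite the angular methyl)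
Conditions: mCPBA, NaHCO3, CH2Cl2, 0 °C
Reagents that add atoms: meta-chloroperoxybenzoic acid OOC(=O)c1cccc(Cl)c1
Why: In this Prilezhaev epoxidation the peracid should approach the exocyclic alkene from the α face, because the axial C10 methyl on the adjacent carbon shields the β face, which places oxygen α and C11 β at C9.

Step 8
Reactants: 10 (1R,2R,4S,4aS,8aS)-2,5,5,8a-tetramethyloctahydro-1H-spiro[naphthalene-1,2'-oxiran]-4-yl acetate
Product: 11 (1S,3R,4R,4aS,8aS)-4-hydroxy-3,4a,8,8-tetramethyl-4-(prop-2-en-1-yl)decahydronaphthalen-1-yl acetate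
Conditions: CH2=CHMgBr (4 equiv), CuBr·SMe2 (2 equiv), THF, −40 to 0 °C; NH4Cl (aq)
Reagents that add atoms: vinylmagnesium bromide C=C[Mg]Br
Why: The preformed divinylcuprate opens the epoxide by SN2 attack at the primary C11, which leaves the C9–O bond and hence the 9α-hydroxyl configuration intact, and organocuprates do not add to the acetate (copper-mediated epoxide opening).

Step 9
Reactants: 11 (1S,3R,4R,4aS,8aS)-4-hydroxy-3,4a,8,8-tetramethyl-4-(prop-2-en-1-yl)decahydronaphthalen-1-yl acetate; 12 3-methylideneoxolan-2-one (α-methylene-γ-butyrolactone)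
Product: 13 (1S,3R,4R,4aS,8aS)-4-hydroxy-3,4a,8,8-tetramethyl-4-[(2E)-2-(2-oxooxolan-3-ylidene)ethyl]decahydronaphthalen-1-yl acetate
Conditions: 12 (5 equiv), second-generation Hoveyda–Grubbs catalyst [RuCl2(H2IMes)(=CH-C6H4-2-OiPr)] (10 mol %), 2,6-dichloro-1,4-benzoquinone (10 mol %), CH2Cl2, 40 °C
Reagents that add atoms: none
Why: Olefin cross-metathesis joins the terminal alkene with the 1,1-disubstituted alkene of 12 with loss of ethene and should give the thermodynamically preferred E-alkylidene lactone, while the quinone additive suppresses ruthenium hydride double-bond migration.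

Step 10
Reactants: 13 (1S,3R,4R,4aS,8aS)-4-hydroxy-3,4a,8,8-tetramethyl-4-[(2E)-2-(2-oxooxolan-3-ylidene)ethyl]decahydronaphthalen-1-yl acetate
Product: 14 (1S,3R,4R,4aS,8aS)-4-hydroxy-3,4a,8,8-tetramethyl-4-[2-(2-oxo-2,5-dihydrofuran-3-yl)ethyl]decahydronaphthalen-1-yl acetate (target)
Conditions: RhCl3·3H2O (10 mol %), EtOH, 80 °C
Reagents that add atoms: none
Why: Rhodium hydride addition–elimination should move the exocyclic C12=C13 bond into the ring (C13=C14) to give the thermodynamically preferred endocyclic butenolide, the exo-to-endo isomerisation known for 2-alkylidene cyclopentanones and α-alkylidene butyrolactones; no stereocentre is involved.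

Compound list
1 | 2,6-dimethyl-1,4-benzoquinone | CC1=CC(=O)C=C(C)C1=O | starting material
2 | 4-methylpenta-1,3-diene | C=CC=C(C)C | starting material
3 | (4aR,8aS)-2,5,5,8a-tetramethyl-4a,5,8,8a-tetrahydronaphthalene-1,4-dione (cis-fused) | O=C1C=C(C)C(=O)[C@@]2(C)CC=CC(C)(C)[C@@H]12 | intermediate
4 | (4aR,8aS)-2,5,5,8a-tetramethyloctahydronaphthalene-1,4-dione (cis-fused, both C2 epimers) | O=C1CC(C)C(=O)[C@@]2(C)CCCC(C)(C)[C@@H]12 | intermediate (not isolated)
5 | (2R,4aS,8aS)-2,5,5,8a-tetramethyloctahydronaphthalene-1,4-dione (trans-fused) | O=C1C[C@@H](C)C(=O)[C@@]2(C)CCCC(C)(C)[C@H]12 | intermediate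
6 | (1S,2R,4S,4aS,8aS)-2,5,5,8a-tetramethyldecahydronaphthalene-1,4-diol (C1 carbinol drawn as the expected equatorial epimer; either epimer serves) | O[C@H]1C[C@@H](C)[C@H](O)[C@@]2(C)CCCC(C)(C)[C@H]12 | intermediate
7 | (1S,3R,4S,4aS,8aS)-4-hydroxy-3,4a,8,8-tetramethyldecahydronaphthalen-1-yl acetate | CC(=O)O[C@H]1C[C@@H](C)[C@H](O)[C@@]2(C)CCCC(C)(C)[C@H]12 | intermediate
8 | (1S,3R,4aS,8aS)-3,4a,8,8-tetramethyl-4-oxodecahydronaphthalen-1-yl acetate | CC(=O)O[C@H]1C[C@@H](C)C(=O)[C@@]2(C)CCCC(C)(C)[C@H]12 | intermediate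
9 | (1S,3R,4aS,8aS)-3,4a,8,8-tetramethyl-4-methylidenedecahydronaphthalen-1-yl acetate | CC(=O)O[C@H]1C[C@@H](C)C(=C)[C@@]2(C)CCCC(C)(C)[C@H]12 | intermediate
10 | (1R,2R,4S,4aS,8aS)-2,5,5,8a-tetramethyloctahydro-1H-spiro[naphthalene-1,2'-oxiran]-4-yl acetate (oxirane oxygen α) | CC(=O)O[C@H]1C[C@@H](C)[C@]3(CO3)[C@@]2(C)CCCC(C)(C)[C@H]12 | intermediate
11 | (1S,3R,4R,4aS,8aS)-4-hydroxy-3,4a,8,8-tetramethyl-4-(prop-2-en-1-yl)decahydronaphthalen-1-yl acetate | CC(=O)O[C@H]1C[C@@H](C)[C@](O)(CC=C)[C@@]2(C)CCCC(C)(C)[C@H]12 | intermediate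
12 | 3-methylideneoxolan-2-one (α-methylene-γ-butyrolactone) | C=C1CCOC1=O | starting material
13 | (1S,3R,4R,4aS,8aS)-4-hydroxy-3,4a,8,8-tetramethyl-4-[(2E)-2-(2-oxooxolan-3-ylidene)ethyl]decahydronaphthalen-1-yl acetate | CC(=O)O[C@H]1C[C@@H](C)[C@](O)(C/C=C3\CCOC3=O)[C@@]2(C)CCCC(C)(C)[C@H]12 | intermediate
14 | (1S,3R,4R,4aS,8aS)-4-hydroxy-3,4a,8,8-tetramethyl-4-[2-(2-oxo-2,5-dihydrofuran-3-yl)ethyl]decahydronaphthalen-1-yl acetate | CC(=O)O[C@H]1C[C@@H](C)[C@](O)(CCC2=CCOC2=O)[C@@]2(C)CCCC(C)(C)[C@H]12 | target

Total step count: 10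
Longest linear sequence: 10 steps (1 to 14; compounds 2 and 12 enter as commercial materials)

Steps most likely to fail

1. Step 1. The Z-methyl group of 2 disfavours the s-cis conformation, so cycloaddition may be outrun by acid-induced oligomerisation of the diene or by a stepwise, non-concerted addition, with loss of conversion or of enantioselectivity. The fallback sets out from 1 and returns at 3. Commercial mesityl oxide is enolised kinetically at its methyl group (LDA, THF, −78 °C) and silylated (TIPSOTf) to the cross-conjugated diene 4-methyl-2-[(triisopropylsilyl)oxy]penta-1,3-diene F1, a far more electron-rich diene of the class for which this catalyst family is best documented. Cycloaddition of F1 to 1 under the step 1 catalyst should give, with the same regiochemical and facial sense, the silyl enol ether (4aR,8aS)-2,5,5,8a-tetramethyl-7-[(triisopropylsilyl)oxy]-4a,5,8,8a-tetrahydronaphthalene-1,4-dione F2. CsF and PhNTf2 in DME convert it into the enol triflate (4aR,8aS)-2,5,5,8a-tetramethyl-1,4-dioxo-1,4,4a,5,8,8a-hexahydronaphthalen-7-yl trifluoromethanesulfonate F3, and palladium-catalysed formate reduction (Pd(OAc)2, PPh3, Bu3N, HCO2H, DMF, 60 °C) removes the triflate to give 3.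

2. Step 8. SN2 attack at C11, which sits next to the fully substituted C9, may be slower than halide opening of the epoxide, Lewis-acid-induced rearrangement of the epoxide by 1,2-hydride shift, or attack on the acetate. The fallback sets out from 9 and returns at 14, so that no nucleophile has to reach C11 and steps 9 and 10 are not needed. Dihydroxylation of 9 (OsO4 cat., NMO, acetone/H2O) from the same α face should give the diol (1S,3R,4R,4aS,8aS)-4-hydroxy-4-(hydroxymethyl)-3,4a,8,8-tetramethyldecahydronaphthalen-1-yl acetate F4. Parikh–Doering oxidation (SO3·pyridine, DMSO, iPr2NEt) gives the non-enolisable hydroxy aldehyde (1S,3R,4R,4aS,8aS)-4-formyl-4-hydroxy-3,4a,8,8-tetramethyldecahydronaphthalen-1-yl acetate F5. Wittig methylenation (Ph3P=CH2, THF, −78 to 0 °C) gives the vinyl carbinol (1S,3R,4R,4aS,8aS)-4-ethenyl-4-hydroxy-3,4a,8,8-tetramethyldecahydronaphthalen-1-yl acetate F6. Hydroboration with 9-BBN (THF) gives the alkylborane (1S,3R,4R,4aS,8aS)-4-[2-(9-borabicyclo[3.3.1]nonan-9-yl)ethyl]-4-hydroxy-3,4a,8,8-tetramethyldecahydronaphthalen-1-yl acetate F7, which is coupled in the same flask with 3-bromofuran-2(5H)-one (PdCl2(dppf), AsPh3, Cs2CO3, DMF/H2O, rt; B-alkyl Suzuki–Miyaura coupling) to give 14 directly.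

3. Step 9. The hindered homoallylic alkene may homodimerise or turn over slowly with the 1,1-disubstituted olefin of 12, and hydride-mediated isomerisation of 12 may consume the partner. The fallback sets out from 11 and returns at 13. Ozonolysis of 11 (O3, CH2Cl2, −78 °C; Me2S) gives the β-hydroxy aldehyde (1S,3R,4R,4aS,8aS)-4-hydroxy-3,4a,8,8-tetramethyl-4-(2-oxoethyl)decahydronaphthalen-1-yl acetate F8. Wittig reaction with the commercial stabilised ylide 3-(triphenyl-λ5-phosphanylidene)oxolan-2-one (toluene, 80 °C) should then give 13 as the E isomer.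

Further compounds
F1 | step 1 | 4-methyl-2-[(triisopropylsilyl)oxy]penta-1,3-diene | C=C(O[Si](C(C)C)(C(C)C)C(C)C)C=C(C)C
F2 | step 1 | (4aR,8aS)-2,5,5,8a-tetramethyl-7-[(triisopropylsilyl)oxy]-4a,5,8,8a-tetrahydronaphthalene-1,4-dione | O=C1C=C(C)C(=O)[C@@]2(C)CC(O[Si](C(C)C)(C(C)C)C(C)C)=CC(C)(C)[C@@H]12
F3 | step 1 | (4aR,8aS)-2,5,5,8a-tetramethyl-1,4-dioxo-1,4,4a,5,8,8a-hexahydronaphthalen-7-yl trifluoromethanesulfonate | O=C1C=C(C)C(=O)[C@@]2(C)CC(OS(=O)(=O)C(F)(F)F)=CC(C)(C)[C@@H]12
F4 | step 8 | (1S,3R,4R,4aS,8aS)-4-hydroxy-4-(hydroxymethyl)-3,4a,8,8-tetramethyldecahydronaphthalen-1-yl acetate | CC(=O)O[C@H]1C[C@@H](C)[C@](O)(CO)[C@@]2(C)CCCC(C)(C)[C@H]12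
F5 | step 8 | (1S,3R,4R,4aS,8aS)-4-formyl-4-hydroxy-3,4a,8,8-tetramethyldecahydronaphthalen-1-yl acetate | CC(=O)O[C@H]1C[C@@H](C)[C@](O)(C=O)[C@@]2(C)CCCC(C)(C)[C@H]12
F6 | step 8 | (1S,3R,4R,4aS,8aS)-4-ethenyl-4-hydroxy-3,4a,8,8-tetramethyldecahydronaphthalen-1-yl acetate | CC(=O)O[C@H]1C[C@@H](C)[C@](O)(C=C)[C@@]2(C)CCCC(C)(C)[C@H]12
F7 | step 8 | (1S,3R,4R,4aS,8aS)-4-[2-(9-borabicyclo[3.3.1]nonan-9-yl)ethyl]-4-hydroxy-3,4a,8,8-tetramethyldecahydronaphthalen-1-yl acetate | CC(=O)O[C@H]1C[C@@H](C)[C@](O)(CCB3C4CCCC3CCC4)[C@@]2(C)CCCC(C)(C)[C@H]12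
F8 | step 9 | (1S,3R,4R,4aS,8aS)-4-hydroxy-3,4a,8,8-tetramethyl-4-(2-oxoethyl)decahydronaphthalen-1-yl acetate | CC(=O)O[C@H]1C[C@@H](C)[C@](O)(CC=O)[C@@]2(C)CCCC(C)(C)[C@H]12
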